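Slowness in these runs comes in rungs, and what the flask can afford depends on which of them spends its partner.

| flask | substrate | partner | precatalyst | remark |
|---|---|---|---|---|
| summer | 0.16 M | 1.3 equiv | 0.2 mol% | run made earlier |
| winter | 0.16 M | 2.1 equiv | 0.2 mol% | run made earlier |
| dusk | 0.080 M | 0.95 equiv | 0.2 mol% | run made earlier |
| flask | 0.16 M | 0.950 equiv | 0.2 mol% |  |

- summer (time / min: target / %, substrate / %): 4.00: 3.4, 95.5; 6.00: 8.0, 92.0; 12.0: 25.1, 76.0; 20.0: 44.2, 55.4; 30.0: 59.1, 40.8; 50.0: 73.0, 28.1
- winter (time / min: target / %, substrate / %): 4.00: 5.6, 92.8; 6.00: 13.2, 85.7; 12.0: 36.4, 63.3; 20.0: 61.6, 38.4; 30.0: 77.6, 20.9; 50.0: 92.8, 5.8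
- dusk (time / min: target / %, substrate / %): 4.00: 0.5, 99.5; 12.0: 6.3, 94.1; 25.0: 15.6, 83.2; 40.0: 26.1, 72.1; 50.0: 31.3, 70.0

(readings scatter by 1 percentage point)



- factor on the rate of making target when 50% of the substrate are converted if precatalyst is charged twice over
- factor on the rate when 50% of the substrate are converted if precatalyst is charged at 1 mol% instead

On the first rung, substrate in the winter run shows a half-life of about 11.1 min between 12.0 min and 20.0 min. The next rung spans 20.0 min, longer than that half-life: from 30.0 min to 50.0 min the logarithmic fall of substrate in the summer run is 0.291 of the winter fall, less than the 0.522 expected if partner went with substrate one for one, so I read a second route losing partner. The last rung reaches the start: summer target grows 2.35-fold from 4.00 min to 6.00 min, near the squared time ratio 2.25, so I read the rate as rising with time while catalyst is released from precatalyst.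

For the flask, 0.0720 M is the partner margin, the partner charged less what 50% conversion consumes. The [partner] at that point is this margin minus what the second route has taken, so arriving earlier saves partner. With [partner] held and catalyst growing steadily from precatalyst, the time to 50% conversion shrinks as the square root of the loading and the rate at that conversion grows by the same root, which gives 1.41 on doubling and 2.24 at 1 mol%; with the saved margin on top, I commit to nearer 2 and nearer 5.00.

The forecast gives 1.6 and 3, holding that “the catalyst order is probably about 0.7”.

The simulation gives 2.26 and 4.72.

    substrate + partner + catalyst → catalyst + target (k = 5800 L² mol⁻² min⁻¹)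
    precatalyst → catalyst (k = 0.0140 min⁻¹)
    partner → decomposed reagent (k = 0.0200 min⁻¹)

At 16.9 min in the flask, partner goes 2.2 times as fast into reaction as into decomposition, and doubled precatalyst multiplies the 33.9 min needed for 50% conversion by 0.605. Decomposed reagent in the flask reaches 0.0565 M at 500 min, below the margin of 0.0720 M by 0.0155 M, and with partner at 0% the target stands at 59.7%.

The numbers in the tables were generated by integration with constants of no real substance, and the scatter is random.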